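Amounts are what I have: the charges, and what each earlier run held over time.

| flask | solid substrate | coupling partner | remark | time |
|---|---|---|---|---|
| south | 0.20 M | 0.50 equiv | run made earlier |  |
| east | 0.20 M | 0.75 equiv | run made earlier |  |
| south-west | 0.30 M | 1 equiv | run made earlier |  |
| flask | 0.20 M | 1.00 equiv |  | 40 min |

| run | time / min | target / % | dissolved substrate / % | solid substrate / % |
|---|---|---|---|---|
| south | 3.00 | 12.0 | 24.2 | 63.5 |
| south | 5.00 | 20.1 | 28.6 | 53.0 |
| south | 8.00 | 26.9 | 31.4 | 42.9 |
| south | 15.0 | 32.4 | 33.5 | 33.3 |
| south | 25.0 | 33.0 | 34.4 | 31.9 |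
| south | 40.0 | 33.1 | 34.3 | 31.4 |
| east | 6.00 | 30.6 | 26.3 | 41.5 |
| east | 12.0 | 45.7 | 31.8 | 23.4 |
| east | 20.0 | 49.5 | 34.2 | 17.1 |
| east | 25.0 | 49.6 | 34.4 | 16.7 |
| east | 30.0 | 49.8 | 34.4 | 15.5 |
| east | 40.0 | 50.1 | 34.5 | 15.5 |
| south-west | 4.00 | 25.1 | 12.3 | 63.0 |
| south-west | 10.0 | 49.8 | 17.8 | 31.7 |
| south-west | 20.0 | 62.1 | 22.0 | 15.6 |
| south-west | 30.0 | 62.8 | 23.7 | 14.2 |
| south-west | 40.0 | 63.0 | 23.9 | 14.6 |

(standard deviation of a reading: 0.5 percentage points)

- as a solid, counted per litre of solution: solid substrate
- at the start none of the solid substrate is in solution
- dissolved substrate means what is dissolved; the solid is not counted in it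

- target at 40 min, in percent of the solid substrate charged
- concentration of dissolved substrate in solution at 40 min, in percent of saturation

The target levels off in each run while solid substrate remains, 15.5% of the charge at the last east reading, so I read the coupling partner as the limiting reagent. But the target falls short of the partner charged. I therefore carry the partner's yield, the final target per equivalent of partner charged 0.668, read from the east run. The south-west run, at 0.30 M of solid substrate, gives a lower 0.630; the east run has this flask's 0.20 M, so I keep the east value for this flask.

My reckoning for the flask is 66.8% target. The remaining 33.2% is 96.2% of the 34.5% that the east solution holds beside solid, so I expect this flask's solution to end a little under saturation.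

The forecast differs slightly, with 65% and 97%: “The solid is therefore essentially exhausted, and the solution ends just below saturation”.

The flask gives 65.1% target. Its dissolved substrate stands at >99.9% of saturation, with 0.444% of the charge still solid.

    solid substrate ⇌ dissolved substrate, rate k1*(cs1 - [dissolved substrate]) while solid is left; crystals form when [dissolved substrate] > cs1 (solubility = 0.0690 M, k = 0.690 min⁻¹)
    dissolved substrate + coupling partner → target (k = 2.90 L mol⁻¹ min⁻¹)
    coupling partner → side product (k = 0.0640 min⁻¹)

In the flask, the coupling partner goes to target 2.0 times as fast as to side product at 3.99 min and 3.1 times as fast at 40.0 min, yet the side step has 99.2% of its turnover behind it at 20.0 min, and the flask's yield is 0.651 against the 0.667 that the early ratio gives. The partner's yield of 0.668 predicts 26.7% for a neighbour at 0.400 equiv, which stands at 27.2%, while in this flask the target moves by 5 points at 0.918 equiv and at 1.08 equiv of coupling partner.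

The readings are calculated for an exercise.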